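**Unit first.** Percent of the substrate charged is the unit of every reading, and it cancels in the ratio c(isomer)/c(target), so runs at different concentrations can be laid side by side.

| setting | Friday's | Saturday's | flask |
|---|---|---|---|
| substrate | 0.20 M | 0.30 M | 0.40 M |
| partner | 2.5 equiv | 2.5 equiv | 2.50 equiv |
| remark | run made earlier | run made earlier |  |
| time |  |  | 3.0 h |

| run | time / h | isomer of the product / % | target / % |
|---|---|---|---|
| Friday's | 0.200 | 23.3 | 48.6 |
| Friday's | 0.333 | 25.5 | 54.3 |
| Friday's | 0.417 | 27.6 | 56.8 |
| Friday's | 0.667 | 27.7 | 57.4 |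
| Friday's | 1.00 | 28.1 | 57.5 |
| Friday's | 1.50 | 27.1 | 58.3 |
| Friday's | 2.50 | 28.1 | 58.5 |
| Saturday's | 0.333 | 26.7 | 57.7 |
| Saturday's | 0.667 | 27.2 | 59.6 |
| Saturday's | 1.00 | 25.6 | 56.9 |
| Saturday's | 1.33 | 26.8 | 56.5 |
| Saturday's | 1.50 | 29.3 | 58.0 |
| Saturday's | 2.00 | 25.7 | 57.1 |
| Saturday's | 2.50 | 27.9 | 58.1 |

(standard deviation of a reading: 1 percentage point)

* ratio of isomer of the product to target at 8.0 s
* ratio of isomer of the product to target at 4.0 min
* ratio of isomer of the product to target at 3.0 h

**Loose bracket.** Saturday's run reads 0.505 at 1.50 h and 0.450 at 1.00 h, which gives a first bound from above and from below, though each end is a single pair of readings with its scatter.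

**Tight bracket.** Summing a run's readings before dividing tightens the bounds to 0.479 on Friday's run and 0.468 on Saturday's. Their mean, 0.474, is the split, the selectivity factor that turns an amount of target into an amount of isomer. My reckoning commits to it at all asked times, but 8.0 s lies far earlier than Friday's first reading at 0.200 h, so that end is an extrapolation from a first ratio of 0.479.

**The forecast.** It gives 0.47 (0.2 to 0.65), 0.47 (0.4 to 0.53) and 0.473 (0.455 to 0.49), the last inside the bracket, and widens early because “fast equilibration hiding a different kinetic ratio cannot be excluded”.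

**The result.** The flask gives 0.476, 0.471 and 0.471, all within the forecast's tolerance, the last inside the bracket.

    substrate + partner → intermediate + by-product (k = 0.0153 M⁻¹ s⁻¹)
    intermediate ⇌ target (K = 5.10, k = 0.721 s⁻¹)
    intermediate ⇌ isomer of the product (K = 2.40, k = 0.346 s⁻¹)
    substrate + intermediate → side product (k = 0.00691 M⁻¹ s⁻¹)
    substrate ⇌ dormant form (K = 1.29, k = 0.0126 s⁻¹)

**The split reused.** The isomer of the product has a half-life of 0.080 min for going back by its own step, short against 3.0 h. The neighbour charged with 0.620 equiv of partner still shows 0.471, inside the range the forecast gave for this flask. In this flask, 58.2% of target times the split gives 27.6% of isomer. In that neighbour, 25.0% of target gives 11.8%, and it holds 11.8% of isomer at 3.00 h.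

Readings and results come from a simulation on assumed constants.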